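**Plan**

- Labels: C1 = CH(OAc) bridge, C2 = methyl-bearing bridgehead, C3, C4=C5 (C5 formyl), C6 = formyl-bearing bridgehead, C7 = side-chain carbon, C8, C9, C1′ = side-chain methine; ring A = C1–C6, ring B = C1, C2, C9, C8, C7, C6.
- Enabling feature: on ring B the C1–O bond and the C6–C5 bond are trans-diaxial, and C5 sits on a three-carbon arm from C2. This is the pattern left when a C1–C6 epoxide is opened at C6, anti, by an enol carbon carried on that arm.
- Cuts: after adjusting the C1 acetate and both formyl groups, C5–C6 (ring A), then C4–C5, C2–C3, C6–CH2O, C2–CH3, and ring B at C7–C8 and C1–C6, back to (R)-citronellal and methyl vinyl ketone.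
- Forward: ring B is built first (steps 1–3), then substituted and epoxidised (steps 4–9); ring A closes in step 10; steps 11–17 set the oxidation levels.
- Stereochemistry: C1′ from citronellal; C7 from the amine catalyst; the C6 carbinol by addition anti to C7; C2 by suprafacial Claisen transfer from that carbinol; the epoxide face anti to the C2 arm and the C7 chain; C6 by inversion and C1 by retention in step 10.

Key step: step 10

Assumption: the (S)-configured diphenylprolinol methyl ether is taken to deliver methyl vinyl ketone to the enamine face that gives the (2S) aldehyde 3, by analogy with other aldehyde α-functionalisations by this catalyst family; if the sense were opposite, the (R)-catalyst would be used and nothing else changes.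

**Step 1**
Reactants: 1 (R)-citronellal; 2 methyl vinyl ketone
Product: 4 (4S)-4-[(2R)-6-methylhept-5-en-2-yl]cyclohex-2-en-1-one, via keto aldehyde 3 (not isolated)
Conditions: (S)-2-[methoxy(diphenyl)methyl]pyrrolidine (5 mol %), ethyl 3,4-dihydroxybenzoate (20 mol %), neat, 4 °C; then KOH, n-Bu4NOH (aq), THF–Et2O, reflux
Reagents that add atoms: none
Why: Enamine-catalysed Michael addition of the aldehyde to the enone forms C7–C8 with the catalyst shielding one enamine face, so C7 is set under catalyst control independently of C1′, and base then closes ring B by intramolecular aldol condensation (Robinson-type annulation).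

**Step 2**
Reactants: 4 (4S)-4-[(2R)-6-methylhept-5-en-2-yl]cyclohex-2-en-1-one
Product: 5 (4S)-1-methyl-4-[(2R)-6-methylhept-5-en-2-yl]cyclohex-2-en-1-ol (both C1 epimers)
Conditions: MeLi, Et2O, −78 °C
Reagents that add atoms: methyllithium, [Li]C
Why: 1,2-Addition of an organolithium to a cyclohexenone should give the tertiary allylic alcohol, whose new carbinol centre is removed in the next step, so its configuration is irrelevant.

**Step 3**
Reactants: 5 (4S)-1-methyl-4-[(2R)-6-methylhept-5-en-2-yl]cyclohex-2-en-1-ol
Product: 6 (6S)-3-methyl-6-[(2R)-6-methylhept-5-en-2-yl]cyclohex-2-en-1-one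
Conditions: [C5H5NH][CrO3Cl] (pyridinium chlorochromate), CH2Cl2, rt
Reagents that add atoms: pyridinium chlorochromate, [O-][Cr](=O)(=O)Cl.c1cc[nH+]cc1
Why: Dauben–Babler oxidative transposition: the tertiary allylic chromate ester undergoes a [3,3] shift and the resulting secondary chromate is oxidised, moving oxygen to C6 and the alkene to C1=C2, and the non-basic medium should leave the now α-positioned C7 unchanged.

**Step 4**
Reactants: 6 (6S)-3-methyl-6-[(2R)-6-methylhept-5-en-2-yl]cyclohex-2-en-1-one; 7 tributyl[(methoxymethoxy)methyl]stannane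
Product: 8 (1R,6S)-1-[(methoxymethoxy)methyl]-3-methyl-6-[(2R)-6-methylhept-5-en-2-yl]cyclohex-2-en-1-ol (hydroxyl cis to the side chain)
Conditions: 7, n-BuLi, THF, −78 °C; then 6, −78 °C
Reagents that add atoms: none
Why: Tin–lithium exchange gives an α-alkoxymethyllithium (a hydroxymethyl anion equivalent) that should add 1,2 to the enone from the face opposite the adjacent C7 substituent (equatorial attack, as with menthone- and piperitone-type ketones), placing the C6 hydroxyl cis to the side chain.

**Step 5**
Reactants: 8 (1R,6S)-1-[(methoxymethoxy)methyl]-3-methyl-6-[(2R)-6-methylhept-5-en-2-yl]cyclohex-2-en-1-ol; 9 trimethyl orthoacetate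
Product: 11 methyl 2-[(1R,4S)-3-[(methoxymethoxy)methyl]-1-methyl-4-[(2R)-6-methylhept-5-en-2-yl]cyclohex-2-en-1-yl]acetate, via ketene acetal 10 (not isolated)
Conditions: MeC(OMe)3 (excess), EtCO2H (cat.), xylene, 140 °C, MeOH distilled off
Reagents that add atoms: none
Why: Johnson–Claisen rearrangement: orthoester exchange and loss of methanol give ketene acetal 10, whose [3,3] shift is suprafacial across the ring allyl unit, so the C6–O bond on the side-chain face is exchanged for the C2–C3 bond on the same face and the quaternary C2 forms with the acetate arm cis to the C7 side chain.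

**Step 6**
Reactants: 11 methyl 2-[(1R,4S)-3-[(methoxymethoxy)methyl]-1-methyl-4-[(2R)-6-methylhept-5-en-2-yl]cyclohex-2-en-1-yl]acetate
Product: 12 methyl 2-[(1R,4S)-3-(hydroxymethyl)-1-methyl-4-[(2R)-6-methylhept-5-en-2-yl]cyclohex-2-en-1-yl]acetate
Conditions: HCl (cat., from AcCl), MeOH, 0 °C → rt
Reagents that add atoms: none
Why: Acid-catalysed transacetalisation of the methoxymethyl ether in methanol should free the allylic alcohol, the methyl ester being unchanged in this solvent and the trisubstituted alkenes tolerating dilute acid at room temperature.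

**Step 7**
Reactants: 12 methyl 2-[(1R,4S)-3-(hydroxymethyl)-1-methyl-4-[(2R)-6-methylhept-5-en-2-yl]cyclohex-2-en-1-yl]acetate
Product: 13 epoxy alcohol: ring B methyl acetate with a C1–C6 epoxide on the face opposite the C2 acetate arm and the C7 side chain (cis to the C2 methyl), C6 bearing CH2OH
Conditions: VO(acac)2 (5 mol %), t-BuOOH, CH2Cl2, 0 °C → rt
Reagents that add atoms: tert-butyl hydroperoxide, CC(C)(C)OO
Why: Vanadium-catalysed hydroxyl-directed epoxidation should react only at the allylic alcohol and leave the side-chain alkene, and the peroxide is delivered to the ring face not covered by the C7 side chain or the C2 arm.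

**Step 8**
Reactants: 13 epoxy alcohol
Product: 14 epoxy silyl ether: as 13 with C6–CH2OSi(t-Bu)Me2
Conditions: t-BuMe2SiCl, imidazole, DMF, rt
Reagents that add atoms: tert-butyldimethylsilyl chloride, CC(C)(C)[Si](C)(C)Cl
Why: Standard silylation of a primary alcohol, which removes the hydroxyl that could chelate the Lewis acid and steer epoxide opening to C1 in step 10.

**Step 9**
Reactants: 14 epoxy silyl ether; 15 methyl acetate
Product: 16 β-keto ester epoxide: ring B epoxide (C1–C6) with the C2 arm CH2C(=O)CH2CO2Me and C6–CH2OSi(t-Bu)Me2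
Conditions: LiN(i-Pr)2, 15 (3 equiv), THF, −78 °C; then 14, −78 → −40 °C; AcOH quench
Reagents that add atoms: none
Why: Crossed Claisen condensation: excess lithium enolate of methyl acetate adds to the methyl ester at low temperature and the product is protected as its enolate, forming C4–C5 and giving the β-keto ester directly, with methoxide as the only alkoxide released so that no ester scrambling occurs.

**Step 10**
Reactants: 16 β-keto ester epoxide
Product: 17 methyl 1-[(tert-butyldimethylsilyloxy)methyl]-3,9-dihydroxy-5-methyl-8-[(2R)-6-methylhept-5-en-2-yl]bicyclo[3.3.1]non-2-ene-2-carboxylate (enol form of the 3-oxo ester; ring configuration as in 24)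
Conditions: Sc(OTf)3 (20 mol %), 2,6-di-tert-butyl-4-methylpyridine (30 mol %), CH2Cl2, −20 → 0 °C
Reagents that add atoms: none
Why: Sc(OTf)3 binds the β-keto ester as a chelated scandium enol and activates the epoxide oxygen; the C6–O bond at the tertiary carbon lengthens, the enol carbon C5 adds to C6 from the face opposite the oxygen, and proton transfer returns the enolised β-keto ester and the C1 alcohol. The closest known reaction type is the Lewis-acid-promoted epoxide-initiated cyclisation terminated by a β-keto ester enol, combined with trans-diaxial (Fürst–Plattner) opening of a cyclohexene oxide. Ring A closes in the 6-endo mode (the C1–C6 bond of the epoxide lies inside the new ring), which completes the bicyclo[3.3.1]nonane. The new stereocentre C6 is set by inversion and is therefore controlled by the epoxide face installed in step 7, while C1 keeps its oxygen with retention, axial on ring B and anti to C5. The step needs attack at C6 and not C1, C- and not O-alkylation, and the enol and not the side-chain alkene as nucleophile: in the half-chair with the C7 side chain pseudo-equatorial the C2 arm is pseudo-axial over C6, so only attack at C6 leads directly to a chair (attack at C1 needs the other half-chair and gives a cis-fused five-membered ring), C6 is the carbon that best carries positive charge, and the metal-bound enol is a stronger π-nucleophile than the remote trisubstituted alkene. The hindered pyridine removes triflic acid that could start proton-initiated side reactions, and the silyl ether prevents chelation-directed opening at C1.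

**Step 11**
Reactants: 17 bicyclic hydroxy β-keto ester
Product: 18 methyl 1-[(tert-butyldimethylsilyloxy)methyl]-9-hydroxy-5-methyl-8-[(2R)-6-methylhept-5-en-2-yl]-3-(trifluoromethanesulfonyloxy)bicyclo[3.3.1]non-2-ene-2-carboxylate
Conditions: NaH (1.1 equiv), PhNTf2, THF, 0 °C → rt
Reagents that add atoms: N-phenylbis(trifluoromethanesulfonimide), O=S(=O)(N(c1ccccc1)S(=O)(=O)C(F)(F)F)C(F)(F)F
Why: O-Sulfonylation of the sodium enolate of a β-keto ester, in which one equivalent of base deprotonates only the 1,3-dicarbonyl so that the hindered C1 hydroxyl stays free.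

**Step 12**
Reactants: 18 enol triflate
Product: 19 methyl 1-[(tert-butyldimethylsilyloxy)methyl]-9-hydroxy-5-methyl-8-[(2R)-6-methylhept-5-en-2-yl]bicyclo[3.3.1]non-2-ene-2-carboxylate
Conditions: Pd(OAc)2 (5 mol %), PPh3, n-Bu3N, HCO2H, DMF, 60 °C
Reagents that add atoms: none
Why: Palladium-catalysed formate reduction of a vinyl triflate (oxidative addition to zerovalent palladium, formate exchange, decarboxylation, reductive elimination) should replace the triflate by hydrogen without touching the alkenes, the alcohol or the silyl ether.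

**Step 13**
Reactants: 19 enoate
Product: 20 1-[(tert-butyldimethylsilyloxy)methyl]-2-(hydroxymethyl)-5-methyl-8-[(2R)-6-methylhept-5-en-2-yl]bicyclo[3.3.1]non-2-en-9-ol
Conditions: i-Bu2AlH, CH2Cl2, −78 → 0 °C; aqueous potassium sodium tartrate (KNaC4H4O6) work-up
Reagents that add atoms: none
Why: 1,2-Reduction of the conjugated ester by i-Bu2AlH gives the allylic alcohol, and because the C6 oxygen stays silylated no lactone can form onto the C5 carboxyl carbon.

**Step 14**
Reactants: 20 allylic alcohol diol
Product: 21 1,2-bis[(tert-butyldimethylsilyloxy)methyl]-5-methyl-8-[(2R)-6-methylhept-5-en-2-yl]bicyclo[3.3.1]non-2-en-9-ol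
Conditions: t-BuMe2SiCl (1.1 equiv), imidazole, CH2Cl2, 0 °C
Reagents that add atoms: tert-butyldimethylsilyl chloride, CC(C)(C)[Si](C)(C)Cl
Why: Selective silylation, since the primary allylic hydroxyl reacts far faster than the axial C1 hydroxyl flanked by two quaternary carbons.

**Step 15**
Reactants: 21 bis-silyl ether alcohol
Product: 22 1,2-bis[(tert-butyldimethylsilyloxy)methyl]-5-methyl-8-[(2R)-6-methylhept-5-en-2-yl]bicyclo[3.3.1]non-2-en-9-yl acetate
Conditions: Ac2O, DMAP, pyridine, 50 °C
Reagents that add atoms: acetic anhydride, CC(=O)OC(C)=O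
Why: DMAP-catalysed acylation of the hindered secondary alcohol, done at a stage with no carbonyl group and no free primary hydroxyl, so that forcing conditions can cause neither retro-aldol cleavage nor acyl transfer.

**Step 16**
Reactants: 22 bis-silyl ether acetate
Product: 23 1,2-bis(hydroxymethyl)-5-methyl-8-[(2R)-6-methylhept-5-en-2-yl]bicyclo[3.3.1]non-2-en-9-yl acetate
Conditions: HF·pyridine, pyridine, THF, 0 °C → rt
Reagents that add atoms: none
Why: Fluoride cleavage of both primary silyl ethers under buffered, slightly acidic conditions that should not promote migration of the C1 acetate.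

**Step 17**
Reactants: 23 diol acetate
Product: 24 (1R,5R,8S,9R)-1,2-diformyl-5-methyl-8-[(2R)-6-methylhept-5-en-2-yl]bicyclo[3.3.1]non-2-en-9-yl acetate (CNP0299929.2)
Conditions: (COCl)2, DMSO, CH2Cl2, −78 °C; then Et3N, −78 → 0 °C
Reagents that add atoms: none
Why: Swern oxidation converts both primary hydroxyls into alkoxysulfonium ions before base is added, so the 1,4-dialdehyde forms without a hydroxy aldehyde/lactol stage that would over-oxidise to a lactone, and the quaternary C6 cannot epimerise.

**Compound list**

1 | (R)-citronellal, (3R)-3,7-dimethyloct-6-enal | O=CC[C@H](C)CCC=C(C)C | starting material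
2 | methyl vinyl ketone (but-3-en-2-one) | CC(=O)C=C | starting material
3 | (2S)-2-[(2R)-6-methylhept-5-en-2-yl]-5-oxohexanal (keto aldehyde, not isolated) | O=C[C@H]([C@H](C)CCC=C(C)C)CCC(C)=O | intermediate
4 | (4S)-4-[(2R)-6-methylhept-5-en-2-yl]cyclohex-2-en-1-one | O=C1C=C[C@H]([C@H](C)CCC=C(C)C)CC1 | intermediate
5 | (4S)-1-methyl-4-[(2R)-6-methylhept-5-en-2-yl]cyclohex-2-en-1-ol, both C1 epimers | CC1(O)C=C[C@H]([C@H](C)CCC=C(C)C)CC1 | intermediate
6 | (6S)-3-methyl-6-[(2R)-6-methylhept-5-en-2-yl]cyclohex-2-en-1-one | CC1=CC(=O)[C@H]([C@H](C)CCC=C(C)C)CC1 | intermediate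
7 | tributyl[(methoxymethoxy)methyl]stannane | CCCC[Sn](CCCC)(CCCC)COCOC | starting material
8 | (1R,6S)-1-[(methoxymethoxy)methyl]-3-methyl-6-[(2R)-6-methylhept-5-en-2-yl]cyclohex-2-en-1-ol | CC1=C[C@@](O)(COCOC)[C@H]([C@H](C)CCC=C(C)C)CC1 | intermediate
9 | trimethyl orthoacetate (1,1,1-trimethoxyethane) | COC(C)(OC)OC | starting material
10 | ketene acetal of 8, 1-(1-methoxyvinyloxy) derivative (not isolated) | CC1=C[C@@](OC(=C)OC)(COCOC)[C@H]([C@H](C)CCC=C(C)C)CC1 | intermediate
11 | methyl 2-[(1R,4S)-3-[(methoxymethoxy)methyl]-1-methyl-4-[(2R)-6-methylhept-5-en-2-yl]cyclohex-2-en-1-yl]acetate | COC(=O)C[C@@]1(C)CC[C@@H]([C@H](C)CCC=C(C)C)C(COCOC)=C1 | intermediate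
12 | methyl 2-[(1R,4S)-3-(hydroxymethyl)-1-methyl-4-[(2R)-6-methylhept-5-en-2-yl]cyclohex-2-en-1-yl]acetate | COC(=O)C[C@@]1(C)CC[C@@H]([C@H](C)CCC=C(C)C)C(CO)=C1 | intermediate
13 | epoxy alcohol: C1–C6 epoxide of 12, oxygen trans to the C2 acetate arm and the C7 side chain | COC(=O)C[C@@]1(C)CC[C@@H]([C@H](C)CCC=C(C)C)[C@]2(CO)O[C@H]12 | intermediate
14 | tert-butyldimethylsilyl ether of 13 | COC(=O)C[C@@]1(C)CC[C@@H]([C@H](C)CCC=C(C)C)[C@]2(CO[Si](C)(C)C(C)(C)C)O[C@H]12 | intermediate
15 | methyl acetate | COC(C)=O | starting material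
16 | β-keto ester epoxide (key-step precursor): C2 arm CH2C(=O)CH2CO2Me, C1–C6 epoxide, C6–CH2OSi(t-Bu)Me2 | COC(=O)CC(=O)C[C@@]1(C)CC[C@@H]([C@H](C)CCC=C(C)C)[C@]2(CO[Si](C)(C)C(C)(C)C)O[C@H]12 | intermediate
17 | methyl 1-[(tert-butyldimethylsilyloxy)methyl]-3,9-dihydroxy-5-methyl-8-[(2R)-6-methylhept-5-en-2-yl]bicyclo[3.3.1]non-2-ene-2-carboxylate (key-step product, enol form) | O[C@@H]1[C@@]2(C)CC(O)=C(C(=O)OC)[C@]1(CO[Si](C)(C)C(C)(C)C)[C@H]([C@H](C)CCC=C(C)C)CC2 | intermediate
18 | enol triflate of 17 | O[C@@H]1[C@@]2(C)CC(OS(=O)(=O)C(F)(F)F)=C(C(=O)OC)[C@]1(CO[Si](C)(C)C(C)(C)C)[C@H]([C@H](C)CCC=C(C)C)CC2 | intermediate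
19 | methyl 1-[(tert-butyldimethylsilyloxy)methyl]-9-hydroxy-5-methyl-8-[(2R)-6-methylhept-5-en-2-yl]bicyclo[3.3.1]non-2-ene-2-carboxylate | O[C@@H]1[C@@]2(C)CC=C(C(=O)OC)[C@]1(CO[Si](C)(C)C(C)(C)C)[C@H]([C@H](C)CCC=C(C)C)CC2 | intermediate
20 | 1-[(tert-butyldimethylsilyloxy)methyl]-2-(hydroxymethyl)-5-methyl-8-[(2R)-6-methylhept-5-en-2-yl]bicyclo[3.3.1]non-2-en-9-ol | O[C@@H]1[C@@]2(C)CC=C(CO)[C@]1(CO[Si](C)(C)C(C)(C)C)[C@H]([C@H](C)CCC=C(C)C)CC2 | intermediate
21 | 1,2-bis[(tert-butyldimethylsilyloxy)methyl]-5-methyl-8-[(2R)-6-methylhept-5-en-2-yl]bicyclo[3.3.1]non-2-en-9-ol | O[C@@H]1[C@@]2(C)CC=C(CO[Si](C)(C)C(C)(C)C)[C@]1(CO[Si](C)(C)C(C)(C)C)[C@H]([C@H](C)CCC=C(C)C)CC2 | intermediate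
22 | 1,2-bis[(tert-butyldimethylsilyloxy)methyl]-5-methyl-8-[(2R)-6-methylhept-5-en-2-yl]bicyclo[3.3.1]non-2-en-9-yl acetate | CC(=O)O[C@@H]1[C@@]2(C)CC=C(CO[Si](C)(C)C(C)(C)C)[C@]1(CO[Si](C)(C)C(C)(C)C)[C@H]([C@H](C)CCC=C(C)C)CC2 | intermediate
23 | 1,2-bis(hydroxymethyl)-5-methyl-8-[(2R)-6-methylhept-5-en-2-yl]bicyclo[3.3.1]non-2-en-9-yl acetate | CC(=O)O[C@@H]1[C@@]2(C)CC=C(CO)[C@]1(CO)[C@H]([C@H](C)CCC=C(C)C)CC2 | intermediate
24 | (1R,5R,8S,9R)-1,2-diformyl-5-methyl-8-[(2R)-6-methylhept-5-en-2-yl]bicyclo[3.3.1]non-2-en-9-yl acetate | CC(=O)O[C@@H]1[C@@]2(C)CC=C(C=O)[C@]1(C=O)[C@H]([C@H](C)CCC=C(C)C)CC2 | target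

**Step count and risks**

Total steps: 17. Longest linear sequence: 17 steps (1 → 24).

Steps most likely to fail:

1. Step 10. The epoxide may open at C1 to give a five-membered ring, the enol oxygen may alkylate instead of C5, the side-chain alkene may capture the developing positive charge at C6, or a 1,2-hydride shift may give a C1 ketone. Fallback: starting from 16, the β-keto ester would be silylated (Me3SiCl, Et3N, DMF) to its trimethylsilyl enol ether F1, a preformed π-nucleophile whose oxygen is blocked. F1 would then be cyclised with BF3·OEt2 in CH2Cl2 at −78 °C (Mukaiyama-type alkylation by the epoxide), a temperature at which the isolated alkene should not take part. Mild aqueous acid work-up removes silicon and the sequence returns to the route at 17.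

2. Step 5. The hot, acidic conditions may ionise or dehydrate the tertiary allylic alcohol to dienes, or the hindered hydroxyl may fail to exchange into the orthoester. Fallback: starting from 8, acetylation (Ac2O, DMAP, Et3N) would give the tertiary allylic acetate F2. Ireland–Claisen rearrangement of its silyl ketene acetal (LiN(i-Pr)2, Me3SiCl, THF, −78 °C then warming) proceeds under basic conditions with the same suprafacial transfer and would give the carboxylic acid F3. Esterification with Me3SiCHN2 in MeOH–toluene returns to the route at 11.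

3. Step 9. Proton transfer may outrun addition at the hindered ester, leading to enolisation of 14 and intramolecular epoxide opening to a cyclopropane, or conversion may stay incomplete. Fallback: starting from 14, partial reduction with i-Bu2AlH (1.1 equiv, CH2Cl2, −78 °C) would give the aldehyde F4. Aldol addition of the lithium enolate of 15 at −78 °C, which is much faster than ester addition, would give the β-hydroxy ester F5 as a mixture of carbinol epimers. Dess–Martin oxidation (NaHCO3, CH2Cl2) returns to the route at 16.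

**Further compounds**

F1 | step 10 | trimethylsilyl enol ether of 16 (methyl 3-(trimethylsilyloxy)but-2-enoate arm, E/Z mixture) | COC(=O)C=C(O[Si](C)(C)C)C[C@@]1(C)CC[C@@H]([C@H](C)CCC=C(C)C)[C@]2(CO[Si](C)(C)C(C)(C)C)O[C@H]12
F2 | step 5 | (1R,6S)-1-[(methoxymethoxy)methyl]-3-methyl-6-[(2R)-6-methylhept-5-en-2-yl]cyclohex-2-en-1-yl acetate | CC1=C[C@@](OC(C)=O)(COCOC)[C@H]([C@H](C)CCC=C(C)C)CC1
F3 | step 5 | 2-[(1R,4S)-3-[(methoxymethoxy)methyl]-1-methyl-4-[(2R)-6-methylhept-5-en-2-yl]cyclohex-2-en-1-yl]acetic acid | OC(=O)C[C@@]1(C)CC[C@@H]([C@H](C)CCC=C(C)C)C(COCOC)=C1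
F4 | step 9 | aldehyde from 14 (C2 arm CH2CHO) | O=CC[C@@]1(C)CC[C@@H]([C@H](C)CCC=C(C)C)[C@]2(CO[Si](C)(C)C(C)(C)C)O[C@H]12
F5 | step 9 | β-hydroxy ester from F4 (C2 arm CH2CH(OH)CH2CO2Me, carbinol epimers) | COC(=O)CC(O)C[C@@]1(C)CC[C@@H]([C@H](C)CCC=C(C)C)[C@]2(CO[Si](C)(C)C(C)(C)C)O[C@H]12
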